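**Assumptions.** (i) BF₃·OEt₂/AcOH acylation of 5-methoxyresorcinol goes ortho to an OH and flanked by OMe, giving 7 as the major isomer. (ii) The BINOL enantiomer in Step 15 that gives 7S is found by a short screen, and the (S,S)-salen-Co catalyst in Step 11 is the one that leaves the (S)-epoxide. (iii) Both are stated as assumptions because I did not derive them from first principles.

## Retrosynthetic overview
1. The chalcone C=C comes from a Claisen–Schmidt condensation of acetophenone 19 with 4-hydroxybenzaldehyde (from 10).
2. In 19, the C7–aryl(ring A) bond and the stereocentre at C7 arise in one late three-component coupling. An acylphloroglucinol (7), an aldehyde (10) and an (E)-alkenylboronic acid (17) react by asymmetric Petasis-type alkenyl transfer to an in-situ ortho-quinone methide.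
3. Boronic acid 17 comes from a terminal alkyne, which comes from opening an (S)-terminal epoxide (hydrolytic kinetic resolution, HKR) with acetylide. The epoxide comes from 3-arylpropanal (Heck reaction of an aryl iodide with allyl alcohol).
4. Ring A (7) comes from resorcinol: Ir-catalysed C–H borylation and oxidation add the third oxygen, then Friedel–Crafts acylation. No new carbocycle is formed in the route; the epoxide is a transient ring.

## Route

**Step 1**
Reactants: 1 resorcinol
Product: 2 1,3-bis(methoxymethoxy)benzene
Conditions: MOMCl, i-Pr₂NEt, CH₂Cl₂, 0 °C → rt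
Reagents that add atoms: MOMCl (ClCOC)
Why: Double O-alkylation protects both phenols as MOM ethers, which survive the basic and oxidative steps that follow.

**Step 2**
Reactants: 2
Product: 3 2-[3,5-bis(methoxymethoxy)phenyl]-4,4,5,5-tetramethyl-1,3,2-dioxaborolane
Conditions: B₂pin₂, [Ir(cod)OMe]₂ (1.5 mol %), dtbpy (3 mol %), THF, 80 °C
Reagents that add atoms: B₂pin₂ (CC1(C)OB(OC1(C)C)B1OC(C)(C)C(C)(C)O1)
Why: Ir-catalysed C–H borylation is sterically controlled, so it occurs only at C5, meta to both OMOM groups. This is the future third oxygen position.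

**Step 3**
Reactants: 3
Product: 4 3,5-bis(methoxymethoxy)phenol
Conditions: 30 % H₂O₂, NaOH (aq), THF, 0 °C → rt
Reagents that add atoms: H₂O₂ (OO)
Why: Oxidative deborylation (boronate peroxide, 1,2-aryl shift) converts Ar–Bpin to Ar–OH, giving the 1,3,5-trioxygenated ring; MOM acetals are base-stable.

**Step 4**
Reactants: 4
Product: 5 1-methoxy-3,5-bis(methoxymethoxy)benzene
Conditions: MeI, K₂CO₃, acetone, rt → 50 °C
Reagents that add atoms: MeI (CI)
Why: Williamson O-methylation installs the C6 methoxy group of ring A.

**Step 5**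
Reactants: 5
Product: 6 5-methoxybenzene-1,3-diol
Conditions: 3 M HCl, MeOH, 50 °C
Reagents that add atoms: none
Why: Acid hydrolysis of the MOM acetals frees the two phenols.

**Step 6**
Reactants: 6
Product: 7 1-(2,4-dihydroxy-6-methoxyphenyl)ethan-1-one
Conditions: AcOH, BF₃·OEt₂, 85 °C
Reagents that add atoms: acetic acid (CC(=O)O)
Why: BF₃-mediated Friedel–Crafts acylation goes ortho to a free OH, and the two equivalent positions flanking OMe give a single constitutional isomer.

**Step 7**
Reactants: 8 4-iodophenol
Product: 9 tert-butyl(4-iodophenoxy)dimethylsilane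
Conditions: TBSCl, imidazole, DMF, rt
Reagents that add atoms: TBSCl (C[Si](C)(C(C)(C)C)Cl)
Why: Silyl protection of the phenol, used for all three 4-hydroxyphenyl units.

**Step 8**
Reactants: 9
Product: 10 4-(TBSO)benzaldehyde
Conditions: n-BuLi, THF, –78 °C; then DMF
Reagents that add atoms: DMF (CN(C)C=O)
Why: Iodine–lithium exchange followed by formylation gives the aldehyde; the aryl silyl ether survives at –78 °C.

**Step 9**
Reactants: 9; 11 allyl alcohol
Product: 12 3-[4-(TBSO)phenyl]propanal
Conditions: Pd(OAc)₂ (2 mol %), n-Bu₄NCl, NaHCO₃, DMF, 60 °C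
Reagents that add atoms: none
Why: Mizoroki–Heck reaction under Jeffery conditions. β-H elimination toward the carbinol carbon gives an enol that tautomerises to the saturated aldehyde.

**Step 10**
Reactants: 12
Product: 13 rac-2-{2-[4-(TBSO)phenyl]ethyl}oxirane
Conditions: Me₃S⁺I⁻, n-BuLi, THF, –10 °C → rt
Reagents that add atoms: trimethylsulfonium iodide (C[S+](C)C.[I-]), which adds CH₂
Why: Corey–Chaykovsky epoxidation of the aldehyde with dimethylsulfonium methylide gives the racemic terminal epoxide.

**Step 11**
Reactants: 13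
Product: 14 (2S)-2-{2-[4-(TBSO)phenyl]ethyl}oxirane
Conditions: (S,S)-(salen)Co(III)OAc (0.5 mol %), H₂O (0.55 equiv), THF, 0 °C → rt
Reagents that add atoms: none (water ends up in the diol by-product, not in 14)
Why: Jacobsen hydrolytic kinetic resolution opens the (R)-epoxide to a diol and leaves the (S)-epoxide in high ee, fixing the C3 configuration.

**Step 12**
Reactants: 14
Product: 15 (3S)-1-[4-(TBSO)phenyl]hex-5-yn-3-ol
Conditions: lithium acetylide·ethylenediamine, DMSO/THF, 0 °C → rt
Reagents that add atoms: lithium acetylide ([Li+].[C-]#C)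
Why: SN2 attack at the unhindered terminal epoxide CH₂ leaves the stereocentre untouched, giving the homopropargylic alcohol.

**Step 13**
Reactants: 15
Product: 16 (3S)-3-(TBSO)-1-[4-(TBSO)phenyl]hex-5-yne
Conditions: TBSOTf, 2,6-lutidine, CH₂Cl₂, 0 °C
Reagents that add atoms: TBSOTf (C[Si](C)(C(C)(C)C)OS(=O)(=O)C(F)(F)F)
Why: Silylation prevents the free alcohol from consuming the borane or binding the boronic acid in later steps.

**Step 14**
Reactants: 16
Product: 17 (1E,4S)-4-(TBSO)-6-[4-(TBSO)phenyl]hex-1-en-1-ylboronic acid
Conditions: catecholborane, THF, 70 °C; then H₂O, rt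
Reagents that add atoms: catecholborane (B1Oc2ccccc2O1); water (O)
Why: Syn-hydroboration of the terminal alkyne gives the (E)-alkenylboronate, and hydrolysis releases the boronic acid. The E geometry of the C5=C6 alkene is set here.

**Step 15 (key late coupling)**
Reactants: 7 acetophenone; 10 aldehyde; 17 boronic acid
Product: 18 acetophenone carrying at C3 the (S)-CH(4-TBSO-C₆H₄)–CH=CH(E)–CH₂–CH(OTBS)–CH₂CH₂–C₆H₄-4-OTBS group
Conditions: 7 (1 equiv), 10 (1.5 equiv), 17 (2 equiv), 3,3′-Br₂-BINOL (20 mol %, the enantiomer that gives (7S)-18), 4 Å MS, PhMe, 40–50 °C, 72 h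
Reagents that add atoms: none (all three components are numbered reactants)
Why: Boronic-acid-assisted phenol–aldehyde condensation gives an ortho-quinone methide at C3, the carbon between the two OH groups, which is doubly activated. The chiral BINOL-boronate then transfers the alkenyl group with retention of E geometry to one face of the o-QM, by asymmetric Petasis-type alkenylation. This sets C7 as S, and the remote C3 centre has negligible influence.

**Step 16**
Reactants: 18
Product: 19 1-{2,4-dihydroxy-6-methoxy-3-[(S)-(4-hydroxyphenyl)((E,4S)-4-hydroxy-6-(4-hydroxyphenyl)hex-1-enyl)methyl]phenyl}ethan-1-one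
Conditions: TBAF, AcOH, THF, 0 °C → rt
Reagents that add atoms: none
Why: Fluoride cleaves all three Si–O bonds, and AcOH buffering avoids base-mediated side reactions. No stereocentre or alkene is affected.

**Step 17**
Reactants: 19; 10
Product: 20 calyxin B
Conditions: KOH, EtOH/H₂O, rt, 48 h; then aq HCl to pH ~4
Reagents that add atoms: none
Why: Claisen–Schmidt aldol condensation of the methyl ketone with the aldehyde gives the (E)-chalcone by thermodynamic dehydration. The aryl TBS ether of 10 is cleaved in situ by hydroxide, and C3 and C7 are not epimerised because C7–H is not acidic enough for KOH/EtOH.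

## Compound list
1 | resorcinol | Oc1cccc(O)c1 | starting material
2 | 1,3-bis(methoxymethoxy)benzene | COCOc1cccc(OCOC)c1 | intermediate
3 | 2-[3,5-bis(methoxymethoxy)phenyl]-4,4,5,5-tetramethyl-1,3,2-dioxaborolane | COCOc1cc(OCOC)cc(B2OC(C)(C)C(C)(C)O2)c1 | intermediate
4 | 3,5-bis(methoxymethoxy)phenol | COCOc1cc(O)cc(OCOC)c1 | intermediate
5 | 1-methoxy-3,5-bis(methoxymethoxy)benzene | COCOc1cc(OC)cc(OCOC)c1 | intermediate
6 | 5-methoxybenzene-1,3-diol | COc1cc(O)cc(O)c1 | intermediate
7 | 1-(2,4-dihydroxy-6-methoxyphenyl)ethan-1-one | COc1cc(O)cc(O)c1C(C)=O | intermediate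
8 | 4-iodophenol | Oc1ccc(I)cc1 | starting material
9 | tert-butyl(4-iodophenoxy)dimethylsilane | Ic1ccc(O[Si](C)(C)C(C)(C)C)cc1 | intermediate
10 | 4-(TBSO)benzaldehyde | O=Cc1ccc(O[Si](C)(C)C(C)(C)C)cc1 | intermediate
11 | allyl alcohol | C=CCO | starting material
12 | 3-[4-(TBSO)phenyl]propanal | O=CCCc1ccc(O[Si](C)(C)C(C)(C)C)cc1 | intermediate
13 | rac-2-{2-[4-(TBSO)phenyl]ethyl}oxirane | C1OC1CCc1ccc(O[Si](C)(C)C(C)(C)C)cc1 | intermediate
14 | (2S)-2-{2-[4-(TBSO)phenyl]ethyl}oxirane | C1O[C@H]1CCc1ccc(O[Si](C)(C)C(C)(C)C)cc1 | intermediate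
15 | (3S)-1-[4-(TBSO)phenyl]hex-5-yn-3-ol | C#CC[C@@H](O)CCc1ccc(O[Si](C)(C)C(C)(C)C)cc1 | intermediate
16 | (3S)-3-(TBSO)-1-[4-(TBSO)phenyl]hex-5-yne | C#CC[C@@H](O[Si](C)(C)C(C)(C)C)CCc1ccc(O[Si](C)(C)C(C)(C)C)cc1 | intermediate
17 | (1E,4S)-4-(TBSO)-6-[4-(TBSO)phenyl]hex-1-en-1-ylboronic acid | OB(O)/C=C/C[C@@H](O[Si](C)(C)C(C)(C)C)CCc1ccc(O[Si](C)(C)C(C)(C)C)cc1 | intermediate
18 | tris-TBS-protected coupled acetophenone | COc1cc(O)c([C@@H](/C=C/C[C@@H](O[Si](C)(C)C(C)(C)C)CCc2ccc(O[Si](C)(C)C(C)(C)C)cc2)c2ccc(O[Si](C)(C)C(C)(C)C)cc2)c(O)c1C(C)=O | intermediate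
19 | deprotected acetophenone | COc1cc(O)c([C@@H](/C=C/C[C@@H](O)CCc2ccc(O)cc2)c2ccc(O)cc2)c(O)c1C(C)=O | intermediate
20 | calyxin B | COc1cc(O)c([C@@H](/C=C/C[C@@H](O)CCc2ccc(O)cc2)c2ccc(O)cc2)c(O)c1C(=O)/C=C/c1ccc(O)cc1 | target

**Total steps:** 17. **Longest linear sequence:** 10 (4-iodophenol → 9 → 12 → 13 → 14 → 15 → 16 → 17 → 18 → 19 → 20), which is 0.59 of the total.

**Three steps most likely to fail**
1. **Step 15 (asymmetric three-component coupling).** Risks are low ee with this very electron-rich o-QM, competing reaction at C5, and bis-arylation. Fallback: run the coupling with an achiral Brønsted acid or boronate promoter to give both C7 epimers, then separate the diastereomers by preparative HPLC (C3 is already enantiopure). A further alternative is an Ir- or Pd-catalysed asymmetric allylic arylation of ring A.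
2. **Step 6 (regioselective acylation of 6).** The acetyl group could end up between the two OH groups instead. Fallback: make 7 by Houben–Hoesch acetylation of phloroglucinol followed by monomethylation and chromatographic separation, which changes the route to ring A.
3. **Step 17 (Claisen–Schmidt on the free polyphenol).** Risks are low conversion and flavanone formation. Fallback: install the chalcone first by condensing 7 with 10 to give the cardamonin analogue, then use that as the phenol component in the Step 15 coupling, so no enolisable ketone is left for the last step.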